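## Structural features

Septeremophilane G is a trinor-eremophilane. Numbering the decalin C1–C10, ring A (C1–C5, C10) is a saturated cyclohexane and ring B (C5–C10) a cross-conjugated 2-hydroxycyclohexa-2,5-dienone (C6=C7(OH), C8=O, C9=C10); the rings share the quaternary C5 and the trigonal C10. Ring A carries four contiguous stereocentres, C2 (OH), C3 (O-acyl), C4 (CH3) and C5 (CH3), and the (2E,4E)-6-methylocta-2,4-dienoyl group on the C3 oxygen carries an isolated fifth one at C6′ (S). Taking β as the face of the C5 methyl group, 4-CH3 and the C3 oxygen are β and the C2 hydroxyl is α; because ring B is flat, ring A has a single chair with 5-CH3 axial, 4-CH3 equatorial and the two oxygens trans-diaxial, the C3 oxygen syn-axial to 5-CH3. The fragile groups are the diosphenol (acidic, oxidisable enol on an electrophilic dienone), the dienoate (conjugate addition, deconjugation towards the allylic C6′ centre) and any α-ketol on the way. The real difficulties are the quaternary C5 flanked by the C4 stereocentre and two sp2 carbons, the acylation of the more hindered of two neighbouring ring A hydroxyls, and the oxidation pattern of ring B. The key step exploits the fact that C5 is bonded both to C6 (α to the oxygenated C7) and to C4 (next to the oxygenated C3): a C6=C7 enol ether can be joined oxidatively to a C4=C5 olefin, and the C4 cation so formed can be quenched by hydride from the C3 carbinol, which leaves the C3 ketone needed for C2 oxygenation.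

## Logic of the disconnections

26 ⇒ 25 ⇒ 18 + 23. The two O–Si bonds and then the C3–O acyl bond are cut. The dienoate tolerates neither enolate chemistry nor hydride, so it is attached last; this splits the target into a core and a side chain. The forward step must acylate a hindered axial alcohol, so the other two hydroxyls are silylated; the trans-diaxial arrangement should prevent acyl migration on desilylation.

23 ⇒ 22 ⇒ 20 + 21, and 20 ⇒ 19. The C4′=C5′ double bond is cut (vinylogous Horner–Wadsworth–Emmons reaction) and the aldehyde is taken back to a chiral-pool alcohol. The gain is a three-step side chain with C6′ bought in; the demand is that the α-branched aldehyde is not epimerised and that the new olefin is E.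

18 ⇒ 17 ⇒ 16 ⇒ 15. The C2–O bond is cut and the C3 carbinol returned to the ketone. This is placed after ring B is finished because only then is ring A locked in one chair, with axial 5-CH3 shielding the β face: oxygen should enter C2 from the α face and hydride should reach C3 from the α face. The gain is that both oxygenated stereocentres derive from one ketone; the demand is kinetic enolisation at C2 in the presence of a dienone and a hydroxyl-directed reduction.

15 ⇒ 14 ⇒ 13 ⇒ 12 ⇒ 10. The C8–O bond is cut and the C9=C10 unsaturation removed. In 10 the C7 carbonyl is flanked by two methylenes, whereas the C3 carbonyl has an α-methyl group next to the quaternary centre, so an amine catalyst should select C7 without a protecting group. The gain is that ring B comes from a plain ketone; the demand is ketone/ketone chemoselectivity and attack at C8, not C6.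

10 ⇒ 9 (key). The C5–C6 bond is cut and the C4 hydrogen is returned to C3, which opens ring B and turns C4 and C5 into a planar olefin. Three features of 9 are deliberate:
- The C3 configuration is not a spectator. The hydride migrates suprafacially, so only the (3S) epimer, with C3–H on the tether face, gives the 4β-methyl group. C4 cannot be left to later equilibration, because next to the C3 ketone the equatorial and axial methyl arrangements differ too little in strain.
- The C3 oxygen is silylated. A free hydroxyl would not survive kinetic enol silylation, and the silyl ether cannot close to an epoxide.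
- Both silyl groups leave to methanol, which is kept to a minimum.

The demand is that hydride shift outruns solvent capture and proton loss.

9 ⇒ 8 ⇒ 7 ⇒ 6. Two O–Si bonds are cut and the methyl ketone is masked as its dioxolane. The carbinol is silylated before the ketal is hydrolysed so that the allylic C3 centre is not ionised by acid. The demand is kinetic deprotonation at the methyl group.

6 ⇒ 5. The C3–H bond is cut (carbonyl reduction). A catalyst-controlled reduction fixes C3 in both enantiomers of 5, so the C10 antipodes become separable diastereomers, of which the 1,4-trans one is 6. The gain is a racemic, two-step enone; the demand is face selectivity independent of C10 and a clean separation.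

5 ⇒ 3 ⇒ 1 + 2. The C5–CH3 bond (methyllithium addition with transposition) and the C10–C9 bond (α′-alkylation) are cut. This gives two commercial building blocks; the demands are alkylation with an unactivated primary bromide and an acid work-up mild enough to spare the dioxolane.

## Other disconnections considered

Alternative 1: The cut is C5–C10 together with C6–C7. Forward, the acyclic triene A1 (a 1-(methoxymethoxy)-2-silyloxy diene tethered to a β-methyl vinyl sulfone) is heated and closes both rings in one intramolecular Diels–Alder reaction to the bicyclic sulfone A2.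
- In its favour: the reaction type is fully precedented, which is better than the chosen key step. C2, C3 and C4 are set and orthogonally protected before cyclisation, so no late oxygenation of ring A and no hydroxyl differentiation is needed, which is also better. Both ring B oxygens arrive with the cycloaddition.
- Against it here: the dienophile is trisubstituted and must form the quaternary C5, so the cycloaddition is likely to need temperatures that endanger the silyl dienol ether. Facial and endo/exo control rest on the conformation of a tether with three stereocentres. A1 needs a long acyclic stereotriad synthesis. A2 still needs sulfone elimination, a separate oxidation to C9=C10 and removal of three kinds of protecting group.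
- Comparison: structurally it is more convergent for ring A and equal for the quaternary centre; mechanistically it is safer; in step economy it is unlikely to be shorter.

Alternative 2: The cuts are C4–CH3 and C5–C6 on a chiral-pool ring A. Forward, Me2CuLi adds to the disiloxane-bridged enone A3 from quinic acid and the enolate is trapped with allyl bromide to give the allyl ketone A4.
- In its favour: the absolute configuration of C2 and C3 comes from the chiral pool with no resolution, which is better than the chosen plan, where half of a racemate is discarded. Both bond formations are textbook chemistry, and trans addition should place the two methyl groups cis.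
- Against it here: no ring is closed. Ring B must be annulated afterwards (a second allylation at C10, ring-closing metathesis with the second-generation Grubbs catalyst, then several oxidation-level changes to the dienone diosphenol). A3 itself takes several steps from quinic acid. The two ring A oxygens share one protecting group, so the C2/C3 differentiation remains for the end, which is equal to the chosen plan.
- Comparison: better in absolute stereocontrol and in precedent, weaker in ring construction, and comparable or longer in steps.

Alternative 3: The cuts are C5–C10 (made in an ene reaction) and C7–C8 (made in a Cope rearrangement). Forward, the 1,2-divinylcyclohexanol A5 is heated with 1,8-diazabicyclo[5.4.0]undec-7-ene; oxy-Cope rearrangement gives the ten-membered enone A6, which closes by a transannular ene reaction to the decalinol A7.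
- In its favour: a reagent-free, redox-neutral cascade builds the quaternary C5 and all ring B carbons in one operation. The C3 carbonyl arrives masked and differentiated, which is better than the chosen plan, where two ketones must be told apart.
- Against it here: the temperature is harsh. A5 needs two adjacent fully substituted carbons and an enantioselective entry. The C4/C5 relationship depends on the conformation of A6. A7 is at a low oxidation level in ring B, so C7–O, C8=O and a regioselective dehydration to C9=C10 all remain, and C2 is still unoxygenated, which is equal to the chosen plan.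
- Comparison: mechanistically precedented and elegant, but the endgame would be longer.

Key step: step 7

Remark: positions are numbered C1–C10 as in the eremophilanes; β is the face of the C5 methyl group.
Remark: 3, 4 and 5 are racemic and drawn without stereodescriptors; 4 is a diastereomer mixture.
Remark: the sense of induction of the oxazaborolidine is taken from the usual model (alkenyl arm as the large group); were it opposite, the (S)-catalyst would be used.
Remark: C8 of 11 and 12 is drawn as expected for L-proline; its configuration is of no consequence because it is erased in step 9.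

## Route

Step 1
Reactants: 1 3-ethoxy-2-methylcyclohex-2-en-1-one; 2 2-(2-bromoethyl)-2-methyl-1,3-dioxolane
Product: 3 rac-3-ethoxy-2-methyl-6-[2-(2-methyl-1,3-dioxolan-2-yl)ethyl]cyclohex-2-en-1-one
Conditions: LiN(iPr)2 (LDA), THF, −78 °C; then 2, DMPU, −78 → 23 °C
Reagents that add atoms: none
Why: Stork–Danheiser α′-alkylation: kinetic deprotonation of the 3-alkoxyenone can occur only at C6, and the bromide is the standard masked 3-oxobutyl electrophile; the future C10–C9 bond is formed (racemic).

Step 2
Reactants: 3 rac-3-ethoxy-2-methyl-6-[2-(2-methyl-1,3-dioxolan-2-yl)ethyl]cyclohex-2-en-1-one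
Product: 5 rac-2,3-dimethyl-4-[2-(2-methyl-1,3-dioxolan-2-yl)ethyl]cyclohex-2-en-1-one, via tertiary allylic carbinol 4 (not isolated)
Conditions: MeLi, Et2O/THF, −78 → 0 °C; then 0.5 M aq. HCl, THF, 0 °C, short contact
Reagents that add atoms: methyllithium, [Li]C; water, O
Why: 1,2-addition to the vinylogous ester followed by acid-induced enol ether hydrolysis and dehydration (Stork–Danheiser transposition) puts the carbonyl at C3 and the new methyl on C5; the tertiary allylic carbinol collapses much faster than the dioxolane hydrolyses.

Step 3
Reactants: 5 rac-2,3-dimethyl-4-[2-(2-methyl-1,3-dioxolan-2-yl)ethyl]cyclohex-2-en-1-one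
Product: 6 (1S,4R)-2,3-dimethyl-4-[2-(2-methyl-1,3-dioxolan-2-yl)ethyl]cyclohex-2-en-1-ol
Conditions: (R)-1-methyl-3,3-diphenyltetrahydro-1H,3H-pyrrolo[1,2-c][1,3,2]oxazaborole ((R)-Me-CBS, 0.2 equiv), BH3·SMe2, THF, −20 °C; MeOH quench; chromatographic separation of the 1,4-trans alcohol from its 1,4-cis diastereomer
Reagents that add atoms: none
Why: Corey–Bakshi–Shibata reduction of an α-substituted cyclohexenone: the catalyst should deliver hydride to the same carbonyl face in both enantiomers of 5 and set the (1S) carbinol, so the C10 antipodes emerge as diastereomers and the trans one is kept. This fixes both C10 (which later controls C5) and C3 (which later controls C4).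

Step 4
Reactants: 6 (1S,4R)-2,3-dimethyl-4-[2-(2-methyl-1,3-dioxolan-2-yl)ethyl]cyclohex-2-en-1-ol
Product: 7 tert-butyl({(1S,4R)-2,3-dimethyl-4-[2-(2-methyl-1,3-dioxolan-2-yl)ethyl]cyclohex-2-en-1-yl}oxy)dimethylsilane
Conditions: TBSCl, imidazole, DMF, 23 °C
Reagents that add atoms: tert-butyldimethylsilyl chloride, CC(C)(C)[Si](C)(C)Cl
Why: Standard silylation of a secondary allylic alcohol; the silyl ether protects the ionisable allylic C3 centre from the acid of step 5 and later serves as the terminating group of the key step.

Step 5
Reactants: 7 tert-butyl({(1S,4R)-2,3-dimethyl-4-[2-(2-methyl-1,3-dioxolan-2-yl)ethyl]cyclohex-2-en-1-yl}oxy)dimethylsilane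
Product: 8 4-[(1R,4S)-4-{[tert-butyl(dimethyl)silyl]oxy}-2,3-dimethylcyclohex-2-en-1-yl]butan-2-one
Conditions: pyridinium p-toluenesulfonate (cat.), acetone/H2O (10:1), 50 °C
Reagents that add atoms: water, O
Why: Mild acid-catalysed ketal hydrolysis; a secondary tert-butyldimethylsilyl ether should survive these conditions.

Step 6
Reactants: 8 4-[(1R,4S)-4-{[tert-butyl(dimethyl)silyl]oxy}-2,3-dimethylcyclohex-2-en-1-yl]butan-2-one
Product: 9 tert-butyl{[(1S,4R)-4-(3-{[tert-butyl(dimethyl)silyl]oxy}but-3-en-1-yl)-2,3-dimethylcyclohex-2-en-1-yl]oxy}dimethylsilane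
Conditions: LiN(iPr)2 (LDA), THF, −78 °C; TBSOTf, −78 °C; Et3N, pentane work-up
Reagents that add atoms: tert-butyldimethylsilyl trifluoromethanesulfonate, CC(C)(C)[Si](C)(C)OS(=O)(=O)C(F)(F)F
Why: Kinetic deprotonation of a methyl ketone at the methyl group and O-silylation of the enolate give the terminal silyl enol ether; no hydroxyl competes because C3–O is already silylated.

Step 7
Reactants: 9 tert-butyl{[(1S,4R)-4-(3-{[tert-butyl(dimethyl)silyl]oxy}but-3-en-1-yl)-2,3-dimethylcyclohex-2-en-1-yl]oxy}dimethylsilane
Product: 10 (4R,5S,10S)-4,5-dimethyl-cis-decalin-3,7-dione (4β,5β-dimethyl, 10β-H)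
Conditions: reticulated vitreous carbon anode, Pt cathode, undivided cell, constant current (2.2 F/mol), LiClO4 (0.1 M), 2,6-lutidine, CH2Cl2/MeOH (9:1), 0 °C
Reagents that add atoms: none
Why: Proposed new method: one-electron oxidation of 9 (at the silyl enol ether or, after intramolecular electron transfer, at the tetrasubstituted olefin) gives a radical cation in which enol ether carbon C6 bonds to olefin carbon C5, leaving a silyloxocarbenium ion at C7 and a tertiary radical at C4; a second electron transfer gives the C4 cation, which is quenched by a suprafacial 1,2-hydride shift from C3, and methanol strips both silyl groups to unveil the C7 and C3 ketones while hydrogen is evolved at the cathode. The closest known reaction type is the anodic coupling of enol ether or silyl enol ether radical cations with trisubstituted olefins, which forges quaternary carbons and ends by solvent capture or proton loss; the hydride-shift ending is the new element and is modelled on the familiar 1,2-hydride shift of β-silyloxy carbocations. Ring B closes in a 6-exo-trig mode onto the C4=C5 olefin, the 7-endo alternative at C4 being disfavoured. C5 is set by the C10 stereocentre: the four-atom tether can reach the C5 p-orbital with perpendicular approach only on its own face, which gives the cis-fused bicycle and places 5-CH3 β. C4 is set by the C3 stereocentre: in the (3S) series C3–H lies on the tether face and can sit pseudo-axial with the bulky silyloxy group pseudo-equatorial, so hydride crosses on that face and leaves 4-CH3 β, cis to 5-CH3. The step needs the hydride shift to outrun solvent capture of the C4 cation, proton loss and over-oxidation; this is secured by the neopentyl-like shielding of C4, by the exothermic formation of a silyloxocarbenium ion, by keeping methanol to the amount needed as silyl acceptor and proton source, and by 2,6-lutidine as buffer.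

Step 8
Reactants: 10 (4R,5S,10S)-4,5-dimethyl-cis-decalin-3,7-dione
Product: 12 (8R)-8-hydroxy-4β,5β-dimethyl-cis-decalin-3,7-dione, via aminooxy ketone 11 (not isolated)
Conditions: L-proline (0.3 equiv), PhNO (slow addition), DMSO, 23 °C; then MeOH, CuSO4·5H2O (0.3 equiv), 0 → 23 °C
Reagents that add atoms: nitrosobenzene, O=Nc1ccccc1
Why: Proline-catalysed α-aminoxylation followed by copper-mediated N–O cleavage: only the C7 carbonyl, flanked by two methylenes, should condense with proline, and its enamine forms away from quaternary C5, so oxygen enters at C8. The C3 ketone (α-methyl next to the quaternary centre) is left alone, so no protecting group is needed.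

Step 9
Reactants: 12 (8R)-8-hydroxy-4β,5β-dimethyl-cis-decalin-3,7-dione
Product: 13 7-hydroxy-4β,5β-dimethyl-10β-H-decal-6-ene-3,8-dione (diosphenol, enol form of the 3,7,8-trione)
Conditions: Dess–Martin periodinane, CH2Cl2, 23 °C
Reagents that add atoms: none
Why: Oxidation of an α-ketol to the 1,2-dione, which enolises to the diosphenol; the conditions are neutral, so the C4 centre next to the C3 ketone should not epimerise.

Step 10
Reactants: 13 7-hydroxy-4β,5β-dimethyl-10β-H-decal-6-ene-3,8-dione
Product: 14 7-hydroxy-4β,5β-dimethyldecala-6,9(10)-diene-3,8-dione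
Conditions: 2,3-dichloro-5,6-dicyano-1,4-benzoquinone (DDQ), 1,4-dioxane, 80 °C
Reagents that add atoms: none
Why: DDQ dehydrogenation: hydride abstraction from C10 of the C8 enol tautomer and loss of the enol proton give the C9=C10 dione, which can enolise only towards C6. Quaternary C5 blocks aromatisation and the saturated C3 ketone should not react; the C10 stereocentre is removed here.

Step 11
Reactants: 14 7-hydroxy-4β,5β-dimethyldecala-6,9(10)-diene-3,8-dione
Product: 15 7-{[tert-butyl(dimethyl)silyl]oxy}-4β,5β-dimethyldecala-6,9(10)-diene-3,8-dione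
Conditions: TBSCl, imidazole, CH2Cl2, 23 °C
Reagents that add atoms: tert-butyldimethylsilyl chloride, CC(C)(C)[Si](C)(C)Cl
Why: O-silylation of the acidic enol hydroxyl, so that it neither consumes base in step 12 nor binds the borohydride of step 13.

Step 12
Reactants: 15 7-{[tert-butyl(dimethyl)silyl]oxy}-4β,5β-dimethyldecala-6,9(10)-diene-3,8-dione
Product: 16 2α-hydroxy-7-{[tert-butyl(dimethyl)silyl]oxy}-4β,5β-dimethyldecala-6,9(10)-diene-3,8-dione
Conditions: KN(SiMe3)2, THF, −78 °C; 2-(phenylsulfonyl)-3-phenyloxaziridine, −78 °C; AcOH quench at −78 °C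
Reagents that add atoms: 2-(phenylsulfonyl)-3-phenyloxaziridine, O=S(=O)(c1ccccc1)N1OC1c1ccccc1
Why: Davis enolate oxidation: kinetic deprotonation should occur at C2 (C4–H is tertiary and shielded, and the vinylogous C1–H is not reached by base held at the C3 carbonyl). Ring A is now one chair with axial 5-CH3 on the β face, so the oxaziridine should add axially from the α face and give the 2α-hydroxyl.

Step 13
Reactants: 16 2α-hydroxy-7-{[tert-butyl(dimethyl)silyl]oxy}-4β,5β-dimethyldecala-6,9(10)-diene-3,8-dione
Product: 17 2α,3β-dihydroxy-7-{[tert-butyl(dimethyl)silyl]oxy}-4β,5β-dimethyldecala-6,9(10)-dien-8-one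
Conditions: Me4NBH(OAc)3, MeCN/AcOH (1:1), −30 → −20 °C
Reagents that add atoms: none
Why: Hydroxyl-directed (Evans–Saksena type) reduction: hydride is delivered from the boron bound to the 2α-oxygen to the α face of C3 and gives the trans-diaxial diol; the same face is favoured sterically because axial attack is blocked by 5-CH3. The dienone and its silyl enol ether are inert to this reagent.

Step 14
Reactants: 17 2α,3β-dihydroxy-7-{[tert-butyl(dimethyl)silyl]oxy}-4β,5β-dimethyldecala-6,9(10)-dien-8-one
Product: 18 3β-hydroxy-2α,7-bis{[tert-butyl(dimethyl)silyl]oxy}-4β,5β-dimethyldecala-6,9(10)-dien-8-one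
Conditions: TBSCl, imidazole, DMF, 23 → 40 °C
Reagents that add atoms: tert-butyldimethylsilyl chloride, CC(C)(C)[Si](C)(C)Cl
Why: Site-selective silylation: the C2 hydroxyl has no syn-axial substituent, whereas the C3 hydroxyl is syn-axial to 5-CH3 and flanked by 4-CH3, so only C2–OH should react.

Step 15
Reactants: 19 (S)-2-methylbutan-1-ol
Product: 20 (S)-2-methylbutanal
Conditions: 2,2,6,6-tetramethylpiperidin-1-oxyl (TEMPO, cat.), PhI(OAc)2, CH2Cl2, 0 → 23 °C; carried on as a solution
Reagents that add atoms: none
Why: Oxoammonium-mediated oxidation of a primary alcohol under non-basic conditions, chosen so that the α-stereocentre is not epimerised.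

Step 16
Reactants: 20 (S)-2-methylbutanal; 21 triethyl 4-phosphonocrotonate
Product: 22 ethyl (2E,4E,6S)-6-methylocta-2,4-dienoate
Conditions: 21, LiN(SiMe3)2, THF, −78 °C; then 20, −78 → 0 °C
Reagents that add atoms: none
Why: Vinylogous Horner–Wadsworth–Emmons olefination, which should form the new C4′=C5′ bond with E geometry; adding the aldehyde to the preformed anion at low temperature limits epimerisation at C6′.

Step 17
Reactants: 22 ethyl (2E,4E,6S)-6-methylocta-2,4-dienoate
Product: 23 (2E,4E,6S)-6-methylocta-2,4-dienoic acid
Conditions: LiOH·H2O, THF/MeOH/H2O, 23 °C; then 1 M HCl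
Reagents that add atoms: lithium hydroxide, [Li+].[OH-]
Why: Saponification of a conjugated ester; the C6′ centre is not acidic enough to be touched by aqueous hydroxide at room temperature.

Step 18
Reactants: 18 3β-hydroxy-2α,7-bis{[tert-butyl(dimethyl)silyl]oxy}-4β,5β-dimethyldecala-6,9(10)-dien-8-one; 23 (2E,4E,6S)-6-methylocta-2,4-dienoic acid
Product: 25 2α,7-bis{[tert-butyl(dimethyl)silyl]oxy}-4β,5β-dimethyl-8-oxodecala-6,9(10)-dien-3β-yl (2E,4E,6S)-6-methylocta-2,4-dienoate, via mixed anhydride 24 (not isolated)
Conditions: 23, 2,4,6-trichlorobenzoyl chloride, Et3N, toluene, 23 °C; then 18, 4-(dimethylamino)pyridine (DMAP), toluene, 60 °C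
Reagents that add atoms: none
Why: Yamaguchi esterification, a standard answer to hindered secondary alcohols; the only free hydroxyl is the one at C3.

Step 19
Reactants: 25 2α,7-bis{[tert-butyl(dimethyl)silyl]oxy}-4β,5β-dimethyl-8-oxodecala-6,9(10)-dien-3β-yl (2E,4E,6S)-6-methylocta-2,4-dienoate
Product: 26 septeremophilane G
Conditions: HF·pyridine, pyridine/THF, 0 → 23 °C
Reagents that add atoms: none
Why: Acidic fluoride cleaves both the enol silyl ether and the secondary silyl ether; under non-basic conditions and with the two oxygens trans-diaxial the acyl group should not migrate from C3 to C2.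

## Compound list

1 | 3-ethoxy-2-methylcyclohex-2-en-1-one | CCOC1=C(C)C(=O)CCC1 | starting material
2 | 2-(2-bromoethyl)-2-methyl-1,3-dioxolane | CC1(CCBr)OCCO1 | starting material
3 | rac-3-ethoxy-2-methyl-6-[2-(2-methyl-1,3-dioxolan-2-yl)ethyl]cyclohex-2-en-1-one | CCOC1=C(C)C(=O)C(CCC2(C)OCCO2)CC1 | intermediate
4 | 3-ethoxy-1,2-dimethyl-6-[2-(2-methyl-1,3-dioxolan-2-yl)ethyl]cyclohex-2-en-1-ol (racemic diastereomer mixture, not isolated) | CCOC1=C(C)C(C)(O)C(CCC2(C)OCCO2)CC1 | intermediate
5 | rac-2,3-dimethyl-4-[2-(2-methyl-1,3-dioxolan-2-yl)ethyl]cyclohex-2-en-1-one | CC1=C(C)C(CCC2(C)OCCO2)CCC1=O | intermediate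
6 | (1S,4R)-2,3-dimethyl-4-[2-(2-methyl-1,3-dioxolan-2-yl)ethyl]cyclohex-2-en-1-ol | CC1(CC[C@H]2CC[C@H](O)C(C)=C2C)OCCO1 | intermediate
7 | tert-butyl({(1S,4R)-2,3-dimethyl-4-[2-(2-methyl-1,3-dioxolan-2-yl)ethyl]cyclohex-2-en-1-yl}oxy)dimethylsilane | CC1(CC[C@H]2CC[C@H](O[Si](C)(C)C(C)(C)C)C(C)=C2C)OCCO1 | intermediate
8 | 4-[(1R,4S)-4-{[tert-butyl(dimethyl)silyl]oxy}-2,3-dimethylcyclohex-2-en-1-yl]butan-2-one | CC(=O)CC[C@H]1CC[C@H](O[Si](C)(C)C(C)(C)C)C(C)=C1C | intermediate
9 | tert-butyl{[(1S,4R)-4-(3-{[tert-butyl(dimethyl)silyl]oxy}but-3-en-1-yl)-2,3-dimethylcyclohex-2-en-1-yl]oxy}dimethylsilane | C=C(O[Si](C)(C)C(C)(C)C)CC[C@H]1CC[C@H](O[Si](C)(C)C(C)(C)C)C(C)=C1C | intermediate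
10 | (4R,5S,10S)-4,5-dimethyl-cis-decalin-3,7-dione | C[C@H]1C(=O)CC[C@@H]2CCC(=O)C[C@]12C | intermediate
11 | (8R)-8-(N-phenylaminooxy)-4β,5β-dimethyl-cis-decalin-3,7-dione (not isolated) | C[C@H]1C(=O)CC[C@@H]2C[C@@H](ONc3ccccc3)C(=O)C[C@]12C | intermediate
12 | (8R)-8-hydroxy-4β,5β-dimethyl-cis-decalin-3,7-dione | C[C@H]1C(=O)CC[C@@H]2C[C@@H](O)C(=O)C[C@]12C | intermediate
13 | 7-hydroxy-4β,5β-dimethyl-10β-H-decal-6-ene-3,8-dione | C[C@H]1C(=O)CC[C@@H]2CC(=O)C(O)=C[C@]12C | intermediate
14 | 7-hydroxy-4β,5β-dimethyldecala-6,9(10)-diene-3,8-dione | C[C@H]1C(=O)CCC2=CC(=O)C(O)=C[C@]12C | intermediate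
15 | 7-{[tert-butyl(dimethyl)silyl]oxy}-4β,5β-dimethyldecala-6,9(10)-diene-3,8-dione | C[C@H]1C(=O)CCC2=CC(=O)C(O[Si](C)(C)C(C)(C)C)=C[C@]12C | intermediate
16 | 2α-hydroxy-7-{[tert-butyl(dimethyl)silyl]oxy}-4β,5β-dimethyldecala-6,9(10)-diene-3,8-dione | C[C@H]1C(=O)[C@H](O)CC2=CC(=O)C(O[Si](C)(C)C(C)(C)C)=C[C@]12C | intermediate
17 | 2α,3β-dihydroxy-7-{[tert-butyl(dimethyl)silyl]oxy}-4β,5β-dimethyldecala-6,9(10)-dien-8-one | C[C@H]1[C@@H](O)[C@H](O)CC2=CC(=O)C(O[Si](C)(C)C(C)(C)C)=C[C@]12C | intermediate
18 | 3β-hydroxy-2α,7-bis{[tert-butyl(dimethyl)silyl]oxy}-4β,5β-dimethyldecala-6,9(10)-dien-8-one | C[C@H]1[C@@H](O)[C@H](O[Si](C)(C)C(C)(C)C)CC2=CC(=O)C(O[Si](C)(C)C(C)(C)C)=C[C@]12C | intermediate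
19 | (S)-2-methylbutan-1-ol | CC[C@H](C)CO | starting material
20 | (S)-2-methylbutanal | CC[C@H](C)C=O | intermediate
21 | triethyl 4-phosphonocrotonate | CCOC(=O)/C=C/CP(=O)(OCC)OCC | starting material
22 | ethyl (2E,4E,6S)-6-methylocta-2,4-dienoate | CC[C@H](C)/C=C/C=C/C(=O)OCC | intermediate
23 | (2E,4E,6S)-6-methylocta-2,4-dienoic acid | CC[C@H](C)/C=C/C=C/C(=O)O | intermediate
24 | (2E,4E,6S)-6-methylocta-2,4-dienoic 2,4,6-trichlorobenzoic anhydride (not isolated) | CC[C@H](C)/C=C/C=C/C(=O)OC(=O)c1c(Cl)cc(Cl)cc1Cl | intermediate
25 | 2α,7-bis{[tert-butyl(dimethyl)silyl]oxy}-4β,5β-dimethyl-8-oxodecala-6,9(10)-dien-3β-yl (2E,4E,6S)-6-methylocta-2,4-dienoate | CC[C@H](C)/C=C/C=C/C(=O)O[C@H]1[C@H](O[Si](C)(C)C(C)(C)C)CC2=CC(=O)C(O[Si](C)(C)C(C)(C)C)=C[C@]2(C)[C@H]1C | intermediate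
26 | septeremophilane G, (2R,3R,4R,5S)-2α,7-dihydroxy-4β,5β-dimethyl-8-oxodecala-6,9(10)-dien-3β-yl (2E,4E,6S)-6-methylocta-2,4-dienoate | CC[C@H](C)/C=C/C=C/C(=O)O[C@H]1[C@H](O)CC2=CC(=O)C(O)=C[C@]2(C)[C@H]1C | target

## Step count and least certain steps

Total: 19 steps. Longest linear sequence: 16 steps (steps 1–14, 18 and 19); the side chain takes steps 15–17.

Step 7 (key step). The most likely failure is that the C4 cation is intercepted by methanol or loses a proton before the hydride shift. Alternatively, the olefin radical cation may lose its allylic C3 hydrogen and be over-oxidised, because closure onto the fully substituted C5 is slow. Fallback by known chemistry, from 9 back to 10: N-bromosuccinimide in THF at −78 °C should convert the silyl enol ether into the bromomethyl ketone F1. Slow addition of Bu3SnH with azobisisobutyronitrile in hot benzene should close ring B by 6-exo cyclisation of the α-keto radical onto C5 and reduce the C4 radical, giving the bicyclic keto silyl ether F2. Fluoride (Bu4NF) should free the keto alcohol F3, and Dess–Martin oxidation returns to 10. In this fallback C4 is set by hydrogen-atom transfer and is not controlled, so its epimer might have to be separated.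

Step 3. The most likely failure is incomplete catalyst control in the mismatched enantiomer of 5, which would lower the enantiomeric purity of the trans alcohol, or a difficult separation of the cis and trans alcohols. Fallback from 5 back to 6: NaBH4/CeCl3·7H2O in MeOH should give the racemic alcohol F4 as a cis/trans mixture. A lipase (from Burkholderia cepacia) with vinyl acetate should acylate the (1R) alcohols to the acetates F5 and leave the (1S) alcohols, from which 6 is separated from its cis isomer F6 by chromatography.

Step 8. The most likely failure is slow enamine formation at a ketone with a β-quaternary centre, so that nitrosobenzene is consumed by self-condensation or N-attack. Fallback from 10 back to 12: pyrrolidine with azeotropic removal of water should give the C7 enamine F7 selectively. Dibenzoyl peroxide followed by aqueous work-up should give the 8-benzoyloxy ketone F8, and K2CO3 in MeOH should release 12 (as a C8 epimer mixture, both epimers converging in step 9).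

Step 10. The most likely failure is sluggish hydride abstraction from the tertiary C10, or further dehydrogenation towards C1–C2 on forcing. Fallback from 13 back to 14: pyridinium tribromide should brominate the enol at C9 to the bromo diosphenol F9, and Li2CO3/LiBr in hot DMF should eliminate hydrogen bromide across C9–C10.

Step 12. The most likely failure is competing vinylogous deprotonation at C1 of the dienone, or addition of the enolate to the sulfonimine formed from the oxidant. Fallback from 15 back to 16 without strong base: TMSOTf/Et3N in CH2Cl2 at −78 °C should give the C2=C3 trimethylsilyl enol ether F10 (amine deprotonation at the unhindered axial C2–H), and Rubottom oxidation with dimethyldioxirane, again from the α face, followed by mild acid should give 16.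

## Further compounds

F1 | step 7 | 1-bromo-4-[(1R,4S)-4-{[tert-butyl(dimethyl)silyl]oxy}-2,3-dimethylcyclohex-2-en-1-yl]butan-2-one | BrCC(=O)CC[C@H]1CC[C@H](O[Si](C)(C)C(C)(C)C)C(C)=C1C
F2 | step 7 | 3β-{[tert-butyl(dimethyl)silyl]oxy}-4β,5β-dimethyl-cis-decalin-7-one | C[C@H]1[C@@H](O[Si](C)(C)C(C)(C)C)CC[C@@H]2CCC(=O)C[C@]12C
F3 | step 7 | 3β-hydroxy-4β,5β-dimethyl-cis-decalin-7-one | C[C@H]1[C@@H](O)CC[C@@H]2CCC(=O)C[C@]12C
F4 | step 3 | rac-2,3-dimethyl-4-[2-(2-methyl-1,3-dioxolan-2-yl)ethyl]cyclohex-2-en-1-ol (cis/trans mixture) | CC1(CCC2CCC(O)C(C)=C2C)OCCO1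
F5 | step 3 | (1R)-2,3-dimethyl-4-[2-(2-methyl-1,3-dioxolan-2-yl)ethyl]cyclohex-2-en-1-yl acetate (both C4 epimers) | CC(=O)O[C@@H]1CCC(CCC2(C)OCCO2)C(C)=C1C
F6 | step 3 | (1S,4S)-2,3-dimethyl-4-[2-(2-methyl-1,3-dioxolan-2-yl)ethyl]cyclohex-2-en-1-ol | CC1(CC[C@@H]2CC[C@H](O)C(C)=C2C)OCCO1
F7 | step 8 | 7-(pyrrolidin-1-yl)-4β,5β-dimethyl-10β-H-decal-7-en-3-one | C[C@H]1C(=O)CC[C@@H]2CC=C(N3CCCC3)C[C@]12C
F8 | step 8 | 8-benzoyloxy-4β,5β-dimethyl-cis-decalin-3,7-dione (C8 epimers) | C[C@H]1C(=O)CC[C@@H]2CC(OC(=O)c3ccccc3)C(=O)C[C@]12C
F9 | step 10 | 9-bromo-7-hydroxy-4β,5β-dimethyl-10β-H-decal-6-ene-3,8-dione | C[C@H]1C(=O)CC[C@@H]2C(Br)C(=O)C(O)=C[C@]12C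
F10 | step 12 | 7-{[tert-butyl(dimethyl)silyl]oxy}-3-(trimethylsilyloxy)-4β,5β-dimethyldecala-2,6,9(10)-trien-8-one | C[C@H]1C(O[Si](C)(C)C)=CCC2=CC(=O)C(O[Si](C)(C)C(C)(C)C)=C[C@]12C
A1 | alternative 1 | acyclic triene, 1-(methoxymethoxy)-2-silyloxy diene tethered to an (E)-2-methylvinyl phenyl sulfone | COCOC=C(O[Si](C)(C)C(C)(C)C)/C=C/C[C@@H](O[Si](C)(C)C(C)(C)C)[C@H](OCc1ccc(OC)cc1)[C@H](C)/C(C)=C/S(=O)(=O)c1ccccc1
A2 | alternative 1 | bicyclic sulfone (Diels–Alder adduct) | C[C@H]1[C@@H](OCc2ccc(OC)cc2)[C@H](O[Si](C)(C)C(C)(C)C)C[C@H]2C=C(O[Si](C)(C)C(C)(C)C)C(OCOC)C(S(=O)(=O)c3ccccc3)[C@]12C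
A3 | alternative 2 | disiloxane-bridged 2-methylcyclohexenone from quinic acid | CC1=C[C@H]2O[Si](C(C)C)(C(C)C)O[Si](C(C)C)(C(C)C)O[C@@H]2CC1=O
A4 | alternative 2 | allyl ketone | C=CC[C@]1(C)[C@@H](C)[C@H]2O[Si](C(C)C)(C(C)C)O[Si](C(C)C)(C(C)C)O[C@@H]2CC1=O
A5 | alternative 3 | 1,2-divinylcyclohexanol ketal (trans-divinyl, configuration at C5 and C10 assumed) | C=C[C@]1(O)CCC2(OCCO2)[C@H](C)[C@@]1(C)C=C
A6 | alternative 3 | (E)-cyclodec-5-enone ketal | O=C1CCC/C=C(C)/[C@@H](C)C2(OCCO2)CC1
A7 | alternative 3 | trans-fused decalinol | C[C@H]1C2(OCCO2)CC[C@@]3(O)CCC=C[C@]13C
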